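The pyran ring F of the lower flavan unit (benzo ring D, aryl ring E) is disconnected across C4–C4a and C2–C3 to a formal [4+2] between an O-aryl oxocarbenium ion (2-oxadiene C4a=C8a–O1–C2+, ring E on C2) and the two-carbon (E)-enamine of benzyloxyacetaldehyde. The key step exploits the nucleophilic C4a of phloroglucinol-type ring D, ortho to O1, and the benzylic, ring-E-stabilised C2: enamine C-alkylation forms C2–C3, the resulting iminium closes onto C4a, and a twofold-symmetric chiral pyrrolidine, later removed reductively, sets C2 and C3. The precursor is a benzotriazolyl N,O-acetal on the ring-D phenol of a 4-arylflavan that already carries the mesquitol unit.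

Key step: step 12

Remark: ring letters are A (benzo), B (aryl), C (pyran) for the upper unit and D, E, F for the lower unit, with locants of each flavan unit; poly-L-leucine, 3,5-bis(benzyloxy)phenol and (2S,5S)-2,5-dimethylpyrrolidine are taken as commercial.

Step 1
Reactants: 1 2,3,4-trihydroxyacetophenone
Product: 2 1-[3,4-bis(benzyloxy)-2-hydroxyphenyl]ethanone
Conditions: BnBr (2.1 equiv), K2CO3, acetone, reflux
Reagents that add atoms: benzyl bromide BrCc1ccccc1
Why: Williamson etherification with K2CO3 alkylates the 3- and 4-OH groups, while the 2-OH, held in a hydrogen bond to the ketone, should stay free.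

Step 2
Reactants: 2 1-[3,4-bis(benzyloxy)-2-hydroxyphenyl]ethanone
Product: 3 1-[3,4-bis(benzyloxy)-2-(methoxymethoxy)phenyl]ethanone
Conditions: NaH, MOMCl, DMF, 0 °C to rt
Reagents that add atoms: chloromethyl methyl ether COCCl
Why: NaH breaks the chelate so that the last phenol is masked as its MOM ether (Williamson-type alkylation), which keeps it out of the base-mediated condensation and epoxidation.

Step 3
Reactants: 3 1-[3,4-bis(benzyloxy)-2-(methoxymethoxy)phenyl]ethanone; 4 3,4-bis(benzyloxy)benzaldehyde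
Product: 5 (E)-2'-(methoxymethoxy)-3,4,3',4'-tetrakis(benzyloxy)chalcone
Conditions: KOH, EtOH/THF, rt
Reagents that add atoms: none
Why: Claisen–Schmidt condensation of the methyl ketone enolate with the non-enolisable aldehyde, followed by dehydration, should give the thermodynamically favoured (E)-enone.

Step 4
Reactants: 5 (E)-2'-(methoxymethoxy)-3,4,3',4'-tetrakis(benzyloxy)chalcone
Product: 6 (2R,3S)-trans-epoxy ketone
Conditions: poly-L-leucine, urea–H2O2, DBU, THF, rt
Reagents that add atoms: hydrogen peroxide (as its urea adduct) OO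
Why: Juliá–Colonna epoxidation, in which the helical poly-L-leucine delivers hydroperoxide to one face of the (E)-enone, should set both epoxide centres as (2R,3S) in the trans-epoxide.

Step 5
Reactants: 6 (2R,3S)-trans-epoxy ketone
Product: 7 (2R,3R)-7,8-bis(benzyloxy)-2-[3,4-bis(benzyloxy)phenyl]-3-hydroxychroman-4-one
Conditions: conc. HCl, MeOH/THF, 55 °C
Reagents that add atoms: none
Why: Acid removes the MOM group and the freed phenol opens the epoxide at the benzylic carbon with inversion (6-endo closure favoured by the electron-rich aryl group), so C3 keeps the epoxide configuration and C2 is set as R in the 2,3-trans dihydroflavonol.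

Step 6
Reactants: 7 (2R,3R)-7,8-bis(benzyloxy)-2-[3,4-bis(benzyloxy)phenyl]-3-hydroxychroman-4-one
Product: 8 (2R,3S,4R)-7,8-bis(benzyloxy)-2-[3,4-bis(benzyloxy)phenyl]chromane-3,4-diol
Conditions: NaBH4, MeOH/THF, 0 °C
Reagents that add atoms: none
Why: Hydride reduction of the ketone gives the flavan-3,4-diol, expected mainly 3,4-trans, although the C4 configuration is lost again in step 8.

Step 7
Reactants: 8 (2R,3S,4R)-7,8-bis(benzyloxy)-2-[3,4-bis(benzyloxy)phenyl]chromane-3,4-diol
Product: 9 (2R,3S,4R)-3,4,7,8-tetrakis(benzyloxy)-2-[3,4-bis(benzyloxy)phenyl]chromane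
Conditions: NaH, BnBr, Bu4NI (cat.), DMF, 0 °C to rt
Reagents that add atoms: benzyl bromide BrCc1ccccc1
Why: Double Williamson benzylation protects O3 for the rest of the route and turns O4 into the benzylic ether leaving group used in step 8.

Step 8
Reactants: 9 (2R,3S,4R)-3,4,7,8-tetrakis(benzyloxy)-2-[3,4-bis(benzyloxy)phenyl]chromane; 10 3,5-bis(benzyloxy)phenol
Product: 11 4-arylflavan phenol (upper unit joined to ring D)
Conditions: 10 (3 equiv), BF3·OEt2 (0.5 equiv), CH2Cl2, −20 to 0 °C
Reagents that add atoms: none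
Why: BF3 ionises the 4-benzyloxy group to a flavan-4-yl cation stabilised by O1 and the 7-benzyloxy group, and Friedel–Crafts attack of the phenol anti to the 3-benzyloxy group should give the 3,4-trans (4S) adduct at a position ortho to the free hydroxyl (flanked by OH and OBn) and not at the more shielded position between the two benzyloxy groups.

Step 9
Reactants: 4 3,4-bis(benzyloxy)benzaldehyde; 12 1H-benzotriazole
Product: 13 1-[[3,4-bis(benzyloxy)phenyl](chloro)methyl]-1H-benzotriazole
Conditions: SOCl2 (1.2 equiv), toluene, 70 °C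
Reagents that add atoms: thionyl chloride O=S(Cl)Cl
Why: Condensation of the aldehyde with benzotriazole to the hemiaminal and its chlorination with SOCl2 give the N-(alpha-chlorobenzyl)benzotriazole, a known type of alkoxyalkylating agent.

Step 10
Reactants: 11 4-arylflavan phenol; 13 1-[[3,4-bis(benzyloxy)phenyl](chloro)methyl]-1H-benzotriazole
Product: 14 benzotriazolyl N,O-acetal on the ring-D oxygen (both epimers at the acetal carbon)
Conditions: NaH, THF/DMF, 0 °C to rt
Reagents that add atoms: none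
Why: The sodium phenoxide displaces chloride from 13 (SN1-like substitution through the benzotriazole-stabilised cation) to give a bench-stable N,O-acetal in which benzotriazole is the group expected to leave on Lewis-acid activation; both epimers converge in step 12.

Step 11
Reactants: 15 (benzyloxy)acetaldehyde; 16 (2S,5S)-2,5-dimethylpyrrolidine
Product: 17 (2S,5S)-1-[(E)-2-(benzyloxy)ethenyl]-2,5-dimethylpyrrolidine
Conditions: 4 Å molecular sieves, CH2Cl2, 0 °C to rt; used crude
Reagents that add atoms: none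
Why: Condensation of the aldehyde with the secondary amine under dehydrating conditions gives the enamine, (E) for steric reasons, whose nucleophilic β-carbon carries the benzyloxy group.

Step 12
Reactants: 14 benzotriazolyl N,O-acetal; 17 (2S,5S)-1-[(E)-2-(benzyloxy)ethenyl]-2,5-dimethylpyrrolidine
Product: 20 ring-F-closed 4-(2,5-dimethylpyrrolidin-1-yl) protected dimer, via O-aryl oxocarbenium benzotriazolide 18 (not isolated), via ring-open iminium benzotriazolide 19 (not isolated)
Conditions: 17 (2 equiv), ZnBr2 (0.3 equiv), 4 Å molecular sieves, CH2Cl2/MeCN, −40 °C to rt; aq. NaHCO3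
Reagents that add atoms: none
Why: Proposed new method: ZnBr2-assisted loss of benzotriazolide from 14 gives the O-aryl oxocarbenium ion 18, which the (E)-enamine 17 attacks through its oxygen-bearing β-carbon (Stork-type C-alkylation, C2–C3), and the resulting iminium ion 19 is captured by C4a of ring D in a 6-endo-trig Mannich-type Friedel–Crafts closure (C4–C4a) that forms ring F, overall a formal inverse-demand [4+2] of a cationic 2-oxadiene. The closest known reaction types are the oxa-Povarov reaction of aryl oxocarbenium ions with alkenes, the Povarov reaction of N-aryl iminium ions with enamines and enamides, and the Lewis-acid displacement of benzotriazole from N-(alpha-alkoxyalkyl)benzotriazoles by electron-rich alkenes. C3 is set by the twofold-symmetric (2S,5S)-2,5-dimethylpyrrolidine, whose methyl group syn to the enamine double bond shields one face of the β-carbon, so that the electrophile adds to the other face and gives 3S. C2 follows from the (E)-geometry of both partners in an endo-type (synclinal) approach with nitrogen over the oxocarbenium oxygen, which places ring E and the benzyloxy group trans (2R) and the amine cis to ring E, the C4 centre being of no consequence because step 13 erases it. The step needs C- over N-alkylation of the enamine and ring closure faster than loss of the ring-D phenoxide from 19 after iminium–enamine tautomerisation; the first is secured because N-alkylation is reversible, the second by the high nucleophilicity of the trialkoxy-substituted ring D, the six-membered transition state and the low temperature, and only C4a can be reached because C8 carries the upper unit and C6 is out of range.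

Step 13
Reactants: 20 ring-F-closed 4-(2,5-dimethylpyrrolidin-1-yl) protected dimer
Product: 21 deca-O-benzyl derivative of the target
Conditions: TFA (10 equiv), Et3SiH (5 equiv), CH2Cl2, 0 °C; aq. NaHCO3
Reagents that add atoms: none
Why: Protonation makes the amine a leaving group on a 2,4,6-trioxygenated benzylic carbon and the cation is trapped by Et3SiH (ionic hydrogenation, the reaction type behind acidolysis of 2,4,6-trimethoxybenzyl groups from nitrogen), which leaves C4 as CH2 and C2 and C3 untouched.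

Step 14
Reactants: 21 deca-O-benzyl derivative of the target
Product: 22 CNP0231186.1, mesquitol-(4α→8)-catechin
Conditions: H2 (1 atm), Pd(OH)2/C, THF/MeOH, rt
Reagents that add atoms: none
Why: Hydrogenolysis over Pd(OH)2/C should cleave all ten benzyl ethers (eight phenolic, two secondary) without touching the stereocentres or the interflavan bond.

Compound list

1 | 2,3,4-trihydroxyacetophenone | CC(=O)c1ccc(O)c(O)c1O | starting material
2 | 1-[3,4-bis(benzyloxy)-2-hydroxyphenyl]ethanone | CC(=O)c1ccc(OCc2ccccc2)c(OCc2ccccc2)c1O | intermediate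
3 | 1-[3,4-bis(benzyloxy)-2-(methoxymethoxy)phenyl]ethanone | CC(=O)c1ccc(OCc2ccccc2)c(OCc2ccccc2)c1OCOC | intermediate
4 | 3,4-bis(benzyloxy)benzaldehyde | O=Cc1ccc(OCc2ccccc2)c(OCc2ccccc2)c1 | starting material
5 | (E)-1-[3,4-bis(benzyloxy)-2-(methoxymethoxy)phenyl]-3-[3,4-bis(benzyloxy)phenyl]prop-2-en-1-one | COCOc1c(C(=O)/C=C/c2ccc(OCc3ccccc3)c(OCc3ccccc3)c2)ccc(OCc2ccccc2)c1OCc1ccccc1 | intermediate
6 | [3,4-bis(benzyloxy)-2-(methoxymethoxy)phenyl][(2R,3S)-3-[3,4-bis(benzyloxy)phenyl]oxiran-2-yl]methanone | COCOc1c(C(=O)[C@@H]2O[C@H]2c2ccc(OCc3ccccc3)c(OCc3ccccc3)c2)ccc(OCc2ccccc2)c1OCc1ccccc1 | intermediate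
7 | (2R,3R)-7,8-bis(benzyloxy)-2-[3,4-bis(benzyloxy)phenyl]-3-hydroxychroman-4-one | O=C1c2ccc(OCc3ccccc3)c(OCc3ccccc3)c2O[C@H](c2ccc(OCc3ccccc3)c(OCc3ccccc3)c2)[C@H]1O | intermediate
8 | (2R,3S,4R)-7,8-bis(benzyloxy)-2-[3,4-bis(benzyloxy)phenyl]chromane-3,4-diol | O[C@@H]1c2ccc(OCc3ccccc3)c(OCc3ccccc3)c2O[C@H](c2ccc(OCc3ccccc3)c(OCc3ccccc3)c2)[C@H]1O | intermediate
9 | (2R,3S,4R)-3,4,7,8-tetrakis(benzyloxy)-2-[3,4-bis(benzyloxy)phenyl]chromane | C(c1ccccc1)O[C@@H]1c2ccc(OCc3ccccc3)c(OCc3ccccc3)c2O[C@H](c2ccc(OCc3ccccc3)c(OCc3ccccc3)c2)[C@H]1OCc1ccccc1 | intermediate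
10 | 3,5-bis(benzyloxy)phenol | Oc1cc(OCc2ccccc2)cc(OCc2ccccc2)c1 | starting material
11 | 3,5-bis(benzyloxy)-2-[(2R,3S,4S)-3,7,8-tris(benzyloxy)-2-[3,4-bis(benzyloxy)phenyl]chroman-4-yl]phenol | C(c1ccccc1)Oc1ccc([C@H]2Oc3c(ccc(OCc4ccccc4)c3OCc3ccccc3)[C@@H](c3c(O)cc(OCc4ccccc4)cc3OCc3ccccc3)[C@@H]2OCc2ccccc2)cc1OCc1ccccc1 | intermediate
12 | 1H-benzotriazole | c1ccc2[nH]nnc2c1 | starting material
13 | 1-[[3,4-bis(benzyloxy)phenyl](chloro)methyl]-1H-benzotriazole (racemic) | ClC(c1ccc(OCc2ccccc2)c(OCc2ccccc2)c1)n1nnc2ccccc21 | intermediate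
14 | 1-[[3,4-bis(benzyloxy)phenyl]{3,5-bis(benzyloxy)-2-[(2R,3S,4S)-3,7,8-tris(benzyloxy)-2-[3,4-bis(benzyloxy)phenyl]chroman-4-yl]phenoxy}methyl]-1H-benzotriazole, both epimers at the acetal carbon | C(c1ccccc1)Oc1ccc([C@H]2Oc3c(ccc(OCc4ccccc4)c3OCc3ccccc3)[C@@H](c3c(OC(n4nnc5ccccc54)c4ccc(OCc5ccccc5)c(OCc5ccccc5)c4)cc(OCc4ccccc4)cc3OCc3ccccc3)[C@@H]2OCc2ccccc2)cc1OCc1ccccc1 | intermediate
15 | (benzyloxy)acetaldehyde | O=CCOCc1ccccc1 | starting material
16 | (2S,5S)-2,5-dimethylpyrrolidine | C[C@H]1CC[C@H](C)N1 | starting material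
17 | (2S,5S)-1-[(E)-2-(benzyloxy)ethenyl]-2,5-dimethylpyrrolidine | C[C@H]1CC[C@H](C)N1/C=C/OCc1ccccc1 | intermediate
18 | O-aryl oxocarbenium benzotriazolide formed from 14 by loss of benzotriazolide (ring-D oxygen doubly bonded to the ring-E benzylic carbon) | C(c1ccccc1)Oc1ccc([C@H]2Oc3c(ccc(OCc4ccccc4)c3OCc3ccccc3)[C@@H](c3c([O+]=Cc4ccc(OCc5ccccc5)c(OCc5ccccc5)c4)cc(OCc4ccccc4)cc3OCc3ccccc3)[C@@H]2OCc2ccccc2)cc1OCc1ccccc1.c1ccc2[n-]nnc2c1 | intermediate
19 | ring-open iminium benzotriazolide: ring-D aryl ether of the (2R,3S)-configured C2–C3 unit (flavan numbering) with C4 as the (2S,5S)-2,5-dimethylpyrrolidinium-ylidene carbon | C(c1ccccc1)Oc1ccc([C@H]2Oc3c(ccc(OCc4ccccc4)c3OCc3ccccc3)[C@@H](c3c(O[C@H](c4ccc(OCc5ccccc5)c(OCc5ccccc5)c4)[C@@H](OCc4ccccc4)C=[N+]4[C@@H](C)CC[C@@H]4C)cc(OCc4ccccc4)cc3OCc3ccccc3)[C@@H]2OCc2ccccc2)cc1OCc1ccccc1.c1ccc2[n-]nnc2c1 | intermediate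
20 | (2R,3S,4R)-3,5,7-tris(benzyloxy)-2-[3,4-bis(benzyloxy)phenyl]-4-[(2S,5S)-2,5-dimethylpyrrolidin-1-yl]-8-[(2R,3S,4S)-3,7,8-tris(benzyloxy)-2-[3,4-bis(benzyloxy)phenyl]chroman-4-yl]chromane (4R expected, 3,4-trans; centre removed in step 13) | C(c1ccccc1)Oc1ccc([C@H]2Oc3c(ccc(OCc4ccccc4)c3OCc3ccccc3)[C@@H](c3c(OCc4ccccc4)cc(OCc4ccccc4)c4c3O[C@H](c3ccc(OCc5ccccc5)c(OCc5ccccc5)c3)[C@@H](OCc3ccccc3)[C@@H]4N3[C@@H](C)CC[C@@H]3C)[C@@H]2OCc2ccccc2)cc1OCc1ccccc1 | intermediate
21 | (2R,3S)-3,5,7-tris(benzyloxy)-2-[3,4-bis(benzyloxy)phenyl]-8-[(2R,3S,4S)-3,7,8-tris(benzyloxy)-2-[3,4-bis(benzyloxy)phenyl]chroman-4-yl]chromane | C(c1ccccc1)Oc1ccc([C@H]2Oc3c(ccc(OCc4ccccc4)c3OCc3ccccc3)[C@@H](c3c(OCc4ccccc4)cc(OCc4ccccc4)c4c3O[C@H](c3ccc(OCc5ccccc5)c(OCc5ccccc5)c3)[C@@H](OCc3ccccc3)C4)[C@@H]2OCc2ccccc2)cc1OCc1ccccc1 | intermediate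
22 | (2R,3S)-2-(3,4-dihydroxyphenyl)-8-[(2R,3S,4S)-2-(3,4-dihydroxyphenyl)-3,7,8-trihydroxychroman-4-yl]chromane-3,5,7-triol (CNP0231186.1) | Oc1ccc([C@H]2Oc3c(ccc(O)c3O)[C@@H](c3c(O)cc(O)c4c3O[C@H](c3ccc(O)c(O)c3)[C@@H](O)C4)[C@@H]2O)cc1O | target

Total step count: 14. Longest linear sequence: 12 steps (1–8, 10, 12, 13, 14); steps 9 and 11 prepare the two side reagents.

Steps most likely to fail

Step 12 (the step carrying the new-method label). The cascade may stop after the first bond: the iminium ion 19 may lose the ring-D phenoxide by elimination, or lose the integrity of C3 by iminium–enamine exchange, before ring closure. The approach topology may also favour the 2,3-cis series, or the facial sense of the enamine may be opposite to the model, in which case the (2R,5R)-amine would be used. Fallback by known chemistry, the two bonds being made one after the other, setting out from 14 and returning at 21. Commercial (S)-4-benzyl-3-[(benzyloxy)acetyl]oxazolidin-2-one would be enolised with TiCl4 and i-Pr2NEt and added to 14 ionised with SnCl4, to give the auxiliary-controlled adduct, the imide F1. LiBH4 would release the auxiliary and give the primary alcohol F2, and DMP would give the aldehyde F3. TFA/Et3SiH would then close ring F by Friedel–Crafts hydroxyalkylation at C4a, with ionic reduction of the benzylic alcohol so formed, to give 21.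

Step 13. Acidolysis may be slow at the hindered tertiary amine, and it may be accompanied by reductive opening of ring F at C2–O1 or by loss of benzyl groups. Fallback setting out from 20 and returning at 22 without passing through 21: hydrogenolysis of 20 over Pd(OH)2/C in THF/MeOH/AcOH at 40 °C. After debenzylation the free ring-D phenols turn the C4 amine into a phenolic Mannich base, which would lose the pyrrolidine through a quinone methide that is hydrogenated to the CH2 group.

Step 8. The cation may attack 10 para to the hydroxyl (between the two benzyloxy groups) or at oxygen, and some 3,4-cis epimer may form. Fallback setting out from 10 and 9 and returning at 11. Bromination of 10 with NBS (CH2Cl2, −78 °C) at the position para to the hydroxyl would give 4-bromo-3,5-bis(benzyloxy)phenol F4, in which only the two equivalent positions ortho to the hydroxyl remain open. The same BF3·OEt2 coupling with 9 would give the brominated coupling product, bromophenol F5. Pd(OAc)2/PPh3 with HCO2Na (DMF, 80 °C) would then remove the bromine without touching the benzyl ethers and give 11.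

Further compounds

F1 | step 12 | (4S)-4-benzyl-3-acyl-oxazolidin-2-one adduct: 2-(benzyloxy)-3-[3,4-bis(benzyloxy)phenyl]-3-(ring-D aryloxy)propanoyl imide with the C2 and C3 centres of ring F as in 21 | C(c1ccccc1)Oc1ccc([C@H]2Oc3c(ccc(OCc4ccccc4)c3OCc3ccccc3)[C@@H](c3c(O[C@H](c4ccc(OCc5ccccc5)c(OCc5ccccc5)c4)[C@@H](OCc4ccccc4)C(=O)N4C(=O)OC[C@@H]4Cc4ccccc4)cc(OCc4ccccc4)cc3OCc3ccccc3)[C@@H]2OCc2ccccc2)cc1OCc1ccccc1
F2 | step 12 | primary alcohol from reductive removal of the auxiliary of F1 | C(c1ccccc1)Oc1ccc([C@H]2Oc3c(ccc(OCc4ccccc4)c3OCc3ccccc3)[C@@H](c3c(O[C@H](c4ccc(OCc5ccccc5)c(OCc5ccccc5)c4)[C@@H](OCc4ccccc4)CO)cc(OCc4ccccc4)cc3OCc3ccccc3)[C@@H]2OCc2ccccc2)cc1OCc1ccccc1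
F3 | step 12 | aldehyde from oxidation of F2 | C(c1ccccc1)Oc1ccc([C@H]2Oc3c(ccc(OCc4ccccc4)c3OCc3ccccc3)[C@@H](c3c(O[C@H](c4ccc(OCc5ccccc5)c(OCc5ccccc5)c4)[C@@H](OCc4ccccc4)C=O)cc(OCc4ccccc4)cc3OCc3ccccc3)[C@@H]2OCc2ccccc2)cc1OCc1ccccc1
F0 | step 13 | none | none
F4 | step 8 | 4-bromo-3,5-bis(benzyloxy)phenol | Oc1cc(OCc2ccccc2)c(Br)c(OCc2ccccc2)c1
F5 | step 8 | 4-bromo-3,5-bis(benzyloxy)-2-[(2R,3S,4S)-3,7,8-tris(benzyloxy)-2-[3,4-bis(benzyloxy)phenyl]chroman-4-yl]phenol | C(c1ccccc1)Oc1ccc([C@H]2Oc3c(ccc(OCc4ccccc4)c3OCc3ccccc3)[C@@H](c3c(O)cc(OCc4ccccc4)c(Br)c3OCc3ccccc3)[C@@H]2OCc2ccccc2)cc1OCc1ccccc1
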